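Count the exchanges first: each exchange standing in a flask has spent one incoming ligand, net.

the same everywhere: starting complex 29 mM; incoming ligand 34.8 mM
- teal: the very flask that is asked about, followed so far
- flask: time 5.0 d

- teal (time / h: complex with two exchanged / %, starting complex / %): 4.00: 11, 31; 12.0: 24, 19; 20.0: 30, 15; 30.0: 32, 14; 40.0: 32, 13; 60.0: 35, 12; 72.0: 34, 11

(scatter of a reading: 2 percentage points)

- removed complex with two exchanged is counted in
- candidate steps: starting complex + incoming ligand -> leaving ligand + complex with one exchanged; complex with one exchanged + incoming ligand -> leaving ligand + complex with two exchanged; complex with two exchanged + incoming ligand <-> leaving ligand + complex with three exchanged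
- additions bring no volume worth counting

- Tuesday's: at 5.0 d add starting complex, 50.0 % of the amount charged, then wait 40 h
- Sunday's: at 5.0 d add incoming ligand, 50.0 % of the amount charged, then wait 40 h
- Saturday's: at 5.0 d take out 90 % of the complex with two exchanged then present, then wait 40 h
- Monday's: change nothing and wait 40 h more

* complex with two exchanged, in percent of the starting complex first charged, at 5.0 d
* the remedy with the largest gain of complex with two exchanged, or "none" below 2 percentage points (Tuesday's / Sunday's / Saturday's / Monday's / none)
* complex with two exchanged present, with what was taken out counted in, in percent of the starting complex first charged, after Tuesday's
* complex with two exchanged present, with what was taken out counted in, in percent of the starting complex first charged, after Saturday's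

Keep one quantity, the spare ligand: the incoming ligand charged beyond one per starting complex, in percent of the starting complex charged, here 20.0 %. With no incoming ligand free, the balance on these steps reads, in the same percent:

[complex with two exchanged] = spare + [starting complex] − 2 × [complex with three exchanged]

Ask what each term needs. An error of one percent of the incoming ligand charge moves the spare ligand by 1.2 percentage points, so the charges must be right. Starting complex passes over point for point, so its scatter of 2 points counts in full unless readings are averaged. Time matters little late in the teal run: starting complex goes from 12 % to 11 % between 60.0 h and 72.0 h, a step smaller than two readings can separate. No reading shows complex with three exchanged, though each point of it counts double, so take it as nil. Take the free ligand as nil too, as an assumption: the first step runs one way, yet starting complex moves by less than the scatter between those two readings.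

My own reckoning averages the last three readings of starting complex:

spare + [starting complex] = 20.0 % + 12.0 % = 32.0 %

The forecast says 34 %, from 32 % to 36 %, so my figure is lower and sits at its low end. It picks Sunday's, with 34 % after Tuesday's and 34 % after Saturday's, on the ground that “the stall means the incoming ligand has run out”.

The flask gives 32.7 %. Sunday's gains 39 points, and Tuesday's and Saturday's end at 32.7 % and 32.7 %.

    starting complex + incoming ligand → leaving ligand + complex with one exchanged (k = 0.00456 L mol⁻¹ s⁻¹)
    complex with one exchanged + incoming ligand → leaving ligand + complex with two exchanged (k = 0.00164 L mol⁻¹ s⁻¹)
    complex with two exchanged + incoming ligand ⇌ leaving ligand + complex with three exchanged (K = 1.00, k = 0.00563 L mol⁻¹ s⁻¹)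

At 1.31 h the half-life of starting complex by its step, 2.1 h, is shorter than that of complex with one exchanged by its step, 5.7 h. Complex with one exchanged is then made 4.02 times faster than it is used up, and at 120 h the flask holds incoming ligand, the limiting reagent, at 0 % of its charge, complex with three exchanged at 0 %, and starting complex at 12.7 %, which with the spare 20.0 % makes 32.7 %. The neighbour charged with 49 mM of starting complex has a spare of −29.0 %, ends with 39 % of starting complex and 0 % of complex with three exchanged, and so holds 10.4 % of complex with two exchanged.

(The numbers in the tables were generated by integration with made-up constants, noise included.)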